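**Strategy.** Ring X, the central dihydropyran (O, Cb, Cc, Ca and C3/C4 of quinolinone A; Ca carries the 2-methylprop-1-enyl group, Cb the ether oxygen), is disconnected at the aryl ether bond O–C4(A) and at Cc–Ca. The O–Cb–Cc unit of the 2,2-dimethylpyran ring Y serves as a 1,3-C,O-dinucleophile, a β-oxido benzyllithium released from the trans-hydroxy selenide of enantioenriched N-methylflindersine oxide. In one operation it adds to the formyl group of 4-chloro-3-formyl-1-methylquinolin-2-one and its alkoxide displaces the vinylogous acid chloride: a formal [3+3] annulation closing ring X. Cb then controls Cc and Ca through dehydration, face-selective hydroboration and stereoretentive Zweifel olefination.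

Key step: step 5

Labels: ring B is the quinolinone fused to ring Y; Cc is the ring-fusion carbon bonded to C3 of ring B. In the bicyclic pyrano[3,2-c]quinolinones, pyran locant C3 = Cb and C4 = Cc.

Remark: the facial sense of the salen–manganese epoxidation is assumed to follow that of 2,2-dimethyl-2H-chromenes, which should give the (3S,4S)-oxide with the (S,S)-ligand; if the fused quinolinone reverses it, the (R,R)-ligand is used.

**Step 1**
Reactants: 1 4-hydroxy-1-methylquinolin-2(1H)-one; 2 3-methylbut-2-enal
Product: 4 N-methylflindersine (2,2,6-trimethyl-2H-pyrano[3,2-c]quinolin-5(6H)-one), via alkylidene quinolinedione 3 (not isolated)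
Conditions: ethylenediammonium diacetate (10 mol%), MeOH, rt to 60 °C
Reagents that add atoms: none
Why: Knoevenagel condensation at C3 of the 1,3-dicarbonyl-type quinolinone gives the 1-oxatriene 3, which should close by oxa-6π electrocyclization to the 2H-pyran; no stereocenter is formed.

**Step 2**
Reactants: 4 N-methylflindersine
Product: 5 (3S,4S)-3,4-epoxy-2,2,6-trimethyl-3,4-dihydro-2H-pyrano[3,2-c]quinolin-5(6H)-one
Conditions: NaOCl (aq, pH 11.3), (S,S)-N,N′-bis(3,5-di-tert-butylsalicylidene)-1,2-cyclohexanediaminomanganese chloride (5 mol%), 4-phenylpyridine N-oxide (20 mol%), CH2Cl2, 0 °C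
Reagents that add atoms: sodium hypochlorite, [Na+].[O-]Cl
Why: Jacobsen epoxidation of a cis-disubstituted 2,2-dimethylchromene-type alkene, in which the chiral salen ligand should direct oxygen transfer to one face and set C3 and C4 together (reagent control).

**Step 3**
Reactants: 5 (3S,4S)-epoxide
Product: 6 (3R,4R)-3-hydroxy-2,2,6-trimethyl-4-(phenylselanyl)-3,4-dihydro-2H-pyrano[3,2-c]quinolin-5(6H)-one
Conditions: PhSeSePh (0.55 equiv), NaBH4, EtOH, 0 °C to rt
Reagents that add atoms: diphenyl diselenide, c1ccc(cc1)[Se][Se]c1ccccc1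
Why: SN2 epoxide opening by the soft benzeneselenolate at benzylic C4 (C3 is screened by the adjacent quaternary carbon) with inversion at C4 should give the trans-hydroxy selenide, leaving the C3–O stereocenter untouched.

**Step 4**
Reactants: 1 4-hydroxy-1-methylquinolin-2(1H)-one
Product: 8 4-chloro-1-methyl-2-oxo-1,2-dihydroquinoline-3-carbaldehyde, via iminium chloride 7 (not isolated)
Conditions: POCl3, DMF, 0 to 70 °C; then H2O
Reagents that add atoms: N,N-dimethylformamide, CN(C)C=O; phosphoryl chloride, O=P(Cl)(Cl)Cl; water, O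
Why: Vilsmeier–Haack reaction, in which the chloroiminium salt formylates nucleophilic C3, the 4-hydroxyl of the vinylogous acid is exchanged for chloride and hydrolysis of 7 frees the aldehyde; no stereocenter.

**Step 5**
Reactants: 6 (3R,4R)-hydroxy selenide; 8 4-chloro-3-formylquinolinone
Product: 11 pentacyclic alcohol (ring X closed; OH on Ca; H on Cc; Cb S; epimers at Ca/Cc), via β-oxido benzyllithium 9 (not isolated), via open-chain dilithium dialkoxide 10 (not isolated)
Conditions: n-BuLi (2.05 equiv), THF, −78 °C; 8, −78 °C; then −78 to 40 °C; H2O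
Reagents that add atoms: none
Why: Butyllithium first removes the hydroxyl proton and then attacks selenium; selenium–lithium exchange expels the benzylic carbanion, so 9 is a 1,3-C,O-dinucleophile whose carbanion adds to the formyl carbon of 8 (Cc–Ca bond) before the lithium alkoxide on Cb attacks C4 of ring A and expels chloride by addition–elimination (O–C4 bond). The closest known reaction types are selenium–lithium exchange of benzylic selenides with carbonyl trapping and intramolecular SNAr etherification of 4-chloroquinolin-2-ones, combined here as a formal anionic [3+3] annulation. Ring X closes in a 6-endo-trig addition–elimination mode, the only ring-forming option because the second alkoxide (on Ca) could only give a four-membered ring. Cb keeps its configuration because its C–O bond is never broken; Cc and Ca arise as epimer mixtures and need no control, since step 6 erases both. The step needs chemoselectivity: exchange at selenium must outrun attack of butyllithium on the lactam carbonyls, and the carbanion must prefer 1,2-addition to the aldehyde over attack at C4–Cl, which the low temperature, the soft selenium centre and the high electrophilicity of the formyl group should secure; loss of lithium oxide from 9 should be slow at −78 °C.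

**Step 6**
Reactants: 11 pentacyclic alcohol
Product: 13 pentacyclic 2H-pyran (Cc=Ca double bond; Cb S), via mesylate 12 (not isolated)
Conditions: MsCl, Et3N, CH2Cl2, 0 °C to rt
Reagents that add atoms: none
Why: Dehydration through the mesylate, whose ionisation gives a cation at Ca stabilised by the enol ether oxygen of ring A; loss of the only β-hydrogen (on Cc) should give the conjugated alkene from all epimers of 11, with Cb untouched.

**Step 7**
Reactants: 13 pentacyclic 2H-pyran
Product: 15 pinacol boronate (Bpin on Ca; CaR/CbS/CcS), via alkylborane 14 (not isolated)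
Conditions: BH3·SMe2, THF, 0 °C to rt; then pinacol, rt
Reagents that add atoms: borane–dimethyl sulfide, C[S+](C)[BH3-]; pinacol, CC(C)(O)C(C)(C)O
Why: Hydroboration with syn addition of H–B, boron going to the less substituted benzylic Ca; attack on the face that carries the hydrogen of Cb (the other face is screened by the gem-dimethyl carbon attached to Cb) should set H on Cc cis to H on Cb (cis ring fusion) and boron on the same face (substrate control from Cb).

**Step 8**
Reactants: 15 pinacol boronate
Product: 18 target CNP0107253.2 (CaR/CbS/CcS), via lithium boronate complex 16 (not isolated), via β-iodo boronate 17 (not isolated)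
Conditions: 2-methylprop-1-enyllithium (from 1-bromo-2-methylprop-1-ene, t-BuLi, Et2O, −78 °C), THF, −78 °C; I2, MeOH, −78 °C; NaOMe, −78 °C to rt
Reagents that add atoms: 1-bromo-2-methylprop-1-ene, CC(C)=CBr
Why: Zweifel olefination, in which the alkenyllithium forms the boronate complex, iodine triggers 1,2-migration of the secondary carbon with retention at Ca and methoxide-induced anti-elimination of boron and iodine gives the alkene, so the 2-methylprop-1-enyl group takes the place of boron.

**Compound list**
1 | 4-hydroxy-1-methylquinolin-2(1H)-one | Cn1c(=O)cc(O)c2ccccc12 | starting material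
2 | 3-methylbut-2-enal | CC(C)=CC=O | starting material
3 | 1-methyl-3-(3-methylbut-2-en-1-ylidene)quinoline-2,4(1H,3H)-dione | CC(C)=CC=C1C(=O)N(C)c2ccccc2C1=O | intermediate
4 | N-methylflindersine, 2,2,6-trimethyl-2H-pyrano[3,2-c]quinolin-5(6H)-one | CC1(C)C=Cc2c(O1)c1ccccc1n(C)c2=O | intermediate
5 | (3S,4S)-3,4-epoxy-2,2,6-trimethyl-3,4-dihydro-2H-pyrano[3,2-c]quinolin-5(6H)-one | CC1(C)Oc2c(c(=O)n(C)c3ccccc23)[C@@H]2O[C@H]12 | intermediate
6 | (3R,4R)-3-hydroxy-2,2,6-trimethyl-4-(phenylselanyl)-3,4-dihydro-2H-pyrano[3,2-c]quinolin-5(6H)-one (trans) | CC1(C)Oc2c(c(=O)n(C)c3ccccc23)[C@@H]([Se]c2ccccc2)[C@@H]1O | intermediate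
7 | [(4-chloro-1-methyl-2-oxo-1,2-dihydroquinolin-3-yl)methylidene]dimethyliminium chloride | C[N+](C)=Cc1c(Cl)c2ccccc2n(C)c1=O.[Cl-] | intermediate
8 | 4-chloro-1-methyl-2-oxo-1,2-dihydroquinoline-3-carbaldehyde | O=Cc1c(Cl)c2ccccc2n(C)c1=O | intermediate
9 | dilithium (3S)-2,2,6-trimethyl-5-oxo-3-oxido-3,4,5,6-tetrahydro-2H-pyrano[3,2-c]quinolin-4-ide | CC1(C)Oc2c(c(=O)n(C)c3ccccc23)[CH-][C@@H]1[O-].[Li+].[Li+] | intermediate
10 | dilithium dialkoxide of (3S)-4-[(4-chloro-1-methyl-2-oxo-1,2-dihydroquinolin-3-yl)(hydroxy)methyl]-3-hydroxy-2,2,6-trimethyl-3,4-dihydro-2H-pyrano[3,2-c]quinolin-5(6H)-one, epimers at C4 and the carbinol carbon | [O-]C(c1c(Cl)c2ccccc2n(C)c1=O)C1c2c(c3ccccc3n(C)c2=O)OC(C)(C)[C@H]1[O-].[Li+].[Li+] | intermediate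
11 | pentacyclic alcohol: ring X closed by the O–C4(A) ether, OH on Ca, H on Cc, Cb (S), epimers at Ca and Cc | OC1c2c(c3ccccc3n(C)c2=O)O[C@H]2C1c1c(c3ccccc3n(C)c1=O)OC2(C)C | intermediate
12 | methanesulfonate of 11 | CS(=O)(=O)OC1c2c(c3ccccc3n(C)c2=O)O[C@H]2C1c1c(c3ccccc3n(C)c1=O)OC2(C)C | intermediate
13 | pentacyclic 2H-pyran: as 11 with a Cc=Ca double bond, Cb (S) | C1c2c(c3ccccc3n(C)c2=O)O[C@H]2C=1c1c(c3ccccc3n(C)c1=O)OC2(C)C | intermediate
14 | alkylborane: BH2 on Ca, H on Cc, both cis to H on Cb | B[C@H]1c2c(c3ccccc3n(C)c2=O)O[C@H]2[C@@H]1c1c(c3ccccc3n(C)c1=O)OC2(C)C | intermediate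
15 | pinacol boronate: Bpin on Ca, (Ca R, Cb S, Cc S), cis-fused rings X/Y | CC1(C)OB(OC1(C)C)[C@H]1c2c(c3ccccc3n(C)c2=O)O[C@H]2[C@@H]1c1c(c3ccccc3n(C)c1=O)OC2(C)C | intermediate
16 | lithium (2-methylprop-1-enyl)boronate complex of 15 | [Li+].CC(C)=C[B-]1(OC(C)(C)C(C)(C)O1)[C@H]1c2c(c3ccccc3n(C)c2=O)O[C@H]2[C@@H]1c1c(c3ccccc3n(C)c1=O)OC2(C)C | intermediate
17 | β-iodo boronate: Ca–CH(Bpin)–C(CH3)2I, configuration at Ca retained | CC(C)(I)C(B1OC(C)(C)C(C)(C)O1)[C@H]1c2c(c3ccccc3n(C)c2=O)O[C@H]2[C@@H]1c1c(c3ccccc3n(C)c1=O)OC2(C)C | intermediate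
18 | CNP0107253.2: (Ca R, Cb S, Cc S), cis-fused rings X/Y, 2-methylprop-1-enyl on Ca cis to both ring-fusion hydrogens | CC(C)=C[C@H]1c2c(c3ccccc3n(C)c2=O)O[C@H]2[C@@H]1c1c(c3ccccc3n(C)c1=O)OC2(C)C | target

**Totals.** Total step count: 8. Longest linear sequence: 7 steps (steps 1, 2, 3, 5, 6, 7, 8).

**Steps most likely to fail**

Step 5. Butyllithium may add to a lactam carbonyl faster than it exchanges at selenium, the β-oxido organolithium may lose lithium oxide before it meets the aldehyde, or ring closure may stall at the open adduct. The fallback keeps selenium on carbon and sets out from 6. LDA (2.2 equiv, THF, −78 °C) should deprotonate the hydroxyl and the benzylic C–H next to selenium to give the α-selanyl carbanion alkoxide F1. F1 adds to 8 to give the open adduct F2, which on warming closes by the same intramolecular SNAr to the β-hydroxy selenide F3. MsCl/Et3N then converts F3 through its mesylate F4, by reductive anti-elimination of the selanyl and oxygen groups via a seleniranium ion, into 13, where the route is rejoined.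

Step 7. Boron may be placed on Cc instead of Ca, borane may approach the wrong alkene face, or a lactam carbonyl may be reduced. The fallback leaves boron chemistry and sets out from 13. Camphorsulfonic acid (cat.) in MeOH/CH2Cl2 at 0 °C should add methanol in the Markovnikov sense, with the proton going to Cc on the less hindered face, to give the methyl ether F5. BF3·OEt2 and potassium trifluoro(2-methylprop-1-en-1-yl)borate in CH2Cl2/MeCN (−40 to 0 °C) then ionise F5 to the cation at Ca, which the alkenyl nucleophile should attack anti to ring Y. This gives 18 directly.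

Step 8. The alkenyllithium may attack a lactam carbonyl, or 1,2-migration of the hindered secondary carbon may be slow, so that iodination occurs without migration. The fallback builds the side chain by homologation and olefination and sets out from 15. Matteson homologation (bromochloromethane, n-BuLi, THF, −78 °C to rt) gives the homologated boronate F6 with retention at Ca. NaBO3·4H2O in THF/H2O gives the primary alcohol F7, and Dess–Martin periodinane gives the aldehyde F8. Wittig reaction with isopropylidenetriphenylphosphorane (isopropyltriphenylphosphonium iodide, KN(SiMe3)2, THF, −78 to 0 °C) gives 18.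

**Further compounds**
F1 | step 5 | dilithium α-phenylselanyl carbanion alkoxide of 6 | CC1(C)Oc2c(c(=O)n(C)c3ccccc23)[C-]([Se]c2ccccc2)[C@@H]1[O-].[Li+].[Li+]
F2 | step 5 | open-chain dilithium dialkoxide, as 10 with PhSe on C4 | [O-]C(c1c(Cl)c2ccccc2n(C)c1=O)C1([Se]c2ccccc2)c2c(c3ccccc3n(C)c2=O)OC(C)(C)[C@H]1[O-].[Li+].[Li+]
F3 | step 5 | pentacyclic β-hydroxy selenide, as 11 with PhSe on Cc, Cb (R) | OC1c2c(c3ccccc3n(C)c2=O)O[C@H]2C1([Se]c1ccccc1)c1c(c3ccccc3n(C)c1=O)OC2(C)C
F4 | step 5 | methanesulfonate of F3 | CS(=O)(=O)OC1c2c(c3ccccc3n(C)c2=O)O[C@H]2C1([Se]c1ccccc1)c1c(c3ccccc3n(C)c1=O)OC2(C)C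
F5 | step 7 | methyl ether: OCH3 on Ca (both epimers), H on Cc cis to H on Cb | COC1c2c(c3ccccc3n(C)c2=O)O[C@H]2[C@@H]1c1c(c3ccccc3n(C)c1=O)OC2(C)C
F6 | step 8 | homologated boronate: CH2Bpin on Ca, configured as 15 | CC1(C)OB(OC1(C)C)C[C@H]1c2c(c3ccccc3n(C)c2=O)O[C@H]2[C@@H]1c1c(c3ccccc3n(C)c1=O)OC2(C)C
F7 | step 8 | primary alcohol: CH2OH on Ca | OC[C@H]1c2c(c3ccccc3n(C)c2=O)O[C@H]2[C@@H]1c1c(c3ccccc3n(C)c1=O)OC2(C)C
F8 | step 8 | aldehyde: CHO on Ca | O=C[C@H]1c2c(c3ccccc3n(C)c2=O)O[C@H]2[C@@H]1c1c(c3ccccc3n(C)c1=O)OC2(C)C
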